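The beta run looks almost like your flask: substrate and free catalyst are charged alike, and the reagent is 0.14 M against your 0.203 M. Yet the two can't end alike. Each turnover takes one reagent and one substrate, and both flasks charge less reagent than substrate , so reagent is the limiting reagent and conversion can reach at most 48.3% in beta and 70.0% in your flask. Reaching 50% needs 0.145 M of reagent. Beta has less than that, while your flask keeps 0.0580 M.

the same everywhere: substrate 0.29 M

| charge | reagent | free catalyst | remark |
|---|---|---|---|
| beta | 0.14 M | 0.29 mM | run made earlier |
| epsilon | 0.30 M | 0.29 mM | run made earlier |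
| eta | 0.203 M | 0.43 mM | run made earlier |
| flask | 0.203 M | 0.29 mM |  |

| run | time / h | target / % | substrate / % |
|---|---|---|---|
| beta | 0.417 | 4.1 | 96.6 |
| beta | 0.833 | 6.8 | 93.8 |
| beta | 1.33 | 9.0 | 90.1 |
| beta | 1.50 | 10.6 | 89.3 |
| beta | 2.00 | 14.2 | 85.9 |
| beta | 2.50 | 16.6 | 82.8 |
| epsilon | 0.167 | 2.1 | 98.2 |
| epsilon | 0.500 | 5.2 | 95.2 |
| epsilon | 0.833 | 7.5 | 91.1 |
| epsilon | 1.33 | 12.6 | 86.8 |
| epsilon | 2.00 | 17.6 | 82.0 |
| epsilon | 2.50 | 21.8 | 77.8 |
| eta | 0.200 | 3.5 | 97.6 |
| eta | 0.667 | 9.6 | 91.6 |
| eta | 1.00 | 12.8 | 87.9 |
| eta | 1.50 | 18.5 | 81.8 |
| eta | 2.50 | 27.5 | 72.1 |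

(standard deviation of a reading: 0.5 percentage points)

- apparent order in free catalyst when 50% of the substrate are converted (percent change of the rate of making target for one percent more free catalyst charged)
- apparent order in reagent when 50% of the substrate are converted (percent change of the rate of making target for one percent more reagent charged)

That small remainder matters. In your flask, one percent more reagent charged means 3.50 percent more reagent left, and this ratio of the charge to the reagent left at the chosen conversion is the leverage. The epsilon run, by the same ratio, has 1.94.

You still need the rate's response to the reagent left, so replace each curve by its mean. By 2.50 h, epsilon shows 1.31 times the target of beta, with mean reagent 0.268 M against 0.116 M. A saturating curve through these two readings has its half-saturation at 0.0839 M, which gives a local order of 0.591 at 0.0580 M. My reckoning for the order in reagent charged is therefore 2.07. Using the charges instead of the means gives 2.31, and that gap is the error the averaging brings.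

The forecast gives 1 in free catalyst and 1.9 in reagent, below my figure, allowing for a local order “reduced somewhat by possible target inhibition”.

The flask gives 1.3 in free catalyst and 2.9 in reagent, which is more than my 2.07.

    reagent + free catalyst → catalyst intermediate A (k = 31.2 M⁻¹ min⁻¹)
    substrate + catalyst intermediate A → catalyst intermediate B (k = 51.5 M⁻¹ min⁻¹)
    catalyst intermediate B ⇌ free catalyst + target (K = 0.180 M, k = 2.34 min⁻¹)
    free catalyst ⇌ dormant form (K = 2.30, k = 0.00309 min⁻¹)

Your flask reaches 50% at 9.33 h, making target at 0.00780 M h⁻¹, and there one percent more on the constants of the step between free catalyst and dormant form changes the rate by −0.26 percent. The reagent order of 2.9 stays below the leverage of 3.50, which is the charge over the 0.0580 M of reagent left at 50% in your flask.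

The numbers in the tables come from a simulation on assumed constants, and the scatter is random.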